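## Structural features

The target is an achiral, planar 1H-indole: a benzene ring (C3a, C4, C5, C6, C7, C7a) fused through the C3a–C7a bond to a pyrrole ring (N1, C2, C3, C3a, C7a), with no stereocenters. Every carbon except C7 carries a heteroatom: bromine at C2, C4, C5 and C6, a methylsulfanyl group at C3, and N1 is unsubstituted. The bromines at C4, C5 and C6 are contiguous and C4–Br stands peri to the sulfur at C3; electrophilic bromination of an indole cannot give this pattern, because the benzene ring reacts at C5 and C6 well before C4. Seen from N1, the benzene half is 3,4,5-tribromoaniline, whose two ortho carbons are equivalent by mirror symmetry, so a carbon attached to either one becomes C3 on C3a without a regiochemical question. In the pyrrole ring, C2 is a one-carbon unit bonded only to N1, C3 and bromine, and C3 is a benzylic carbon bearing sulfur. The fragile groups are the 2-bromoindole (acid- and light-sensitive), the sulfide (easily oxidised, and liable to migrate or be lost from C3 under acid) and the aryl bromides, which exclude alkyllithium reagents and reductive conditions. The real difficulty is to close the pyrrole ring beside the crowded C4–Br with sulfur already on C3, under conditions that the C–Br bonds survive. The key step exploits the C3–S bond and the isolated carbon C2: sulfur makes the benzylic C3–H acidic enough for an amide base, and C2 can be the carbon of an isocyanide on N1, so the pyrrole ring is closed at the C2–C3 bond.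

## Logic of the disconnections

**10 to 9 (C2–Br).** The C2–Br bond is cut last. In 9, C3 is blocked by sulfur and the benzene ring is deactivated by three bromines, so C2 is the only position left for an electrophile. The acid-sensitive 2-bromoindole is then carried through no other step. The gain is one halogen less and a robust precursor. The demand is one equivalent of a mild bromonium source at low temperature, so that sulfur is not oxidised and C7 and N1 are left alone.

**9 to 6 (C2–C3, the key disconnection).** The pyrrole ring is opened at its C2–C3 bond, not at N1–C2 or N1–C7a. C2 becomes the terminal carbon of an isocyanide on N1, and C3 becomes a benzylic CH2 that carries the sulfur. In the forward direction the carbanion at C3 (7) adds to the isocyanide carbon, and 8 results after a proton shift. In one sentence: the pyrrole ring is closed at C2–C3 by attack of a sulfur-stabilised benzylic carbanion on the ortho isocyanide carbon of 6. The gain is that the bicyclic heteroaromatic falls back on a benzene whose nitrogen and C3 are already attached, C2 enters at the correct oxidation level, and the sulfur the target needs at C3 is the group that makes the closure possible. The demand is selective benzylic deprotonation in the presence of three aryl bromides and one acidic ring C–H, hence a lithium amide at low temperature and never an alkyllithium.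

**6 to 5 to 4 (N1–C2).** The isocyanide carbon is removed from nitrogen by way of the formamide: 6 comes from 5 by dehydration, and 5 from 4 by N-formylation. The gain is that C2 is traced to a one-carbon acylating agent at the formic acid oxidation level. The demand is a dehydration that neither oxidises nor alkylates the sulfide and that outruns attack of sulfur on the activated formyl carbon.

**4 to 1 (C3–C3a).** The bond between the benzylic carbon and the ring is cut. Forward, it is made by a [2,3]-sigmatropic shift of the sulfur ylide that derives from 2 and 3, which moves a CH2–S–CH3 unit from nitrogen-bound sulfur to the ortho carbon. The shift is intramolecular and ortho-specific, and it does not depend on the nucleophilicity of the deactivated ring. Because the two ortho carbons of 1 are equivalent, only one product can form, and C3 arrives together with its sulfur from a simple dialkyl sulfide. The gain is that 4 falls back on symmetrical 1, which already holds the three bromines in their final positions. The demand is N–S bond formation by a weakly nucleophilic aniline and control of a second ortho-alkylation.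

## Other disconnections considered

**Alternative 1:** (the first that comes to mind) Cut the C3–S and C2–Br bonds on a finished indole nucleus. Forward, 4,5,6-tribromo-1H-indole A1 would be sulfenylated at C3 by electrophilic substitution to give 9 and then brominated at C2. The chosen plan is preferred because A1 cannot be reached by brominating indole (C4, peri to C3, is expected to be the last benzene position to react). A1 would therefore need its own ring synthesis on a tribrominated benzene. The real problem is thus only postponed: the pyrrole ring is first built without sulfur and sulfur is added afterwards, at a cost of more steps.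

**Alternative 2:** Cut C3–C3a together with the N1–C2 amide bond of an oxindole. Forward, the azasulfonium ylide from 1 and an α-(methylsulfanyl)acetic ester would rearrange by a [2,3] shift, and the amino ester would lactamise to 4,5,6-tribromo-3-(methylsulfanyl)-1,3-dihydro-2H-indol-2-one A2 (racemic). A phosphorus oxybromide reagent would then turn the lactam carbonyl into the C2–Br bond. This plan is shorter on paper. It is set aside for two reasons. It closes the ring at nitrogen in the textbook manner for 3-sulfanyl indoles. More importantly, the target-forming step would be a hot, strongly acidic bromodehydration that releases HBr. Under such conditions the enolisable C3–H of A2 and the acid-labile C3 sulfenyl group are expected to suffer side reactions, whereas the chosen plan ends with a cold, near-neutral bromination.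

**Alternative 3:** Cut N1–C7a and C3–C3a at the benzene ring, so that both ring substituents arrive on an aryne. Forward, 3,4,5-tribromobenzyne A3 would take up the nitrogen of an N-sulfonyl glycine ester at the aryne carbon remote from bromine (the future C7a). The inductively withdrawing C–Br distorts the aryne so that the developing aryl anion sits next to bromine (the future C3a), where it would attack the ester carbon to give 4,5,6-tribromo-1-(4-methylbenzenesulfonyl)-1,2-dihydro-3H-indol-3-one A4. The sides would be right, but the chosen plan is preferred on three grounds:
- A3 needs a precursor with four contiguous substituents, and its generation through aryl-metal species flanked by bromines invites bromine migration.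
- A4 carries oxygen at C3, no sulfur and no bromine at C2, so several functional group operations and an N-deprotection would follow.
- The benzene half is the easy part of this target, since symmetrical 1 already provides it.

Key step: step 4

Assumption: 3,4,5-tribromoaniline (1) is taken as a commercially available compound. The target is achiral, so no configuration has to be set.

## Steps

Step 1
Reactants: 1 3,4,5-tribromoaniline
Product: 4 3,4,5-tribromo-2-[(methylsulfanyl)methyl]aniline, via azasulfonium chloride 2 (not isolated), via sulfilimine 3 (not isolated)
Conditions: NCS, Me2S, ClCH2CH2Cl, −20 °C; then Et3N, −20 °C to 80 °C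
Reagents that add atoms: dimethyl sulfide, CSC
Why: Gassman ortho-alkylation of an aniline: NCS and Me2S form the Corey–Kim chlorosulfonium reagent, the nitrogen of 1 attacks its sulfur to give 2, Et3N frees sulfilimine 3, and the ylide tautomer of 3 undergoes the Sommelet–Hauser [2,3]-sigmatropic shift to an ortho carbon and rearomatises to 4. Both ortho carbons of 1 are equivalent, the shift is intramolecular and so indifferent to the deactivated ring, and a stoichiometric amount of reagent should limit a second alkylation.

Step 2
Reactants: 4 3,4,5-tribromo-2-[(methylsulfanyl)methyl]aniline
Product: 5 N-{3,4,5-tribromo-2-[(methylsulfanyl)methyl]phenyl}formamide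
Conditions: HCO2H, Ac2O (premixed, 55 °C), THF, 0 °C to rt
Reagents that add atoms: formic acid, OC=O (used as acetic formic anhydride, CC(=O)OC=O)
Why: N-Formylation with the mixed anhydride, which transfers its more electrophilic formyl group even to a weakly nucleophilic, ortho-substituted aniline; the sulfide and the aryl bromides are inert.

Step 3
Reactants: 5 N-{3,4,5-tribromo-2-[(methylsulfanyl)methyl]phenyl}formamide
Product: 6 1,2,3-tribromo-5-isocyano-4-[(methylsulfanyl)methyl]benzene
Conditions: POCl3, Et3N, CH2Cl2, −20 to 0 °C
Reagents that add atoms: none
Why: Ugi dehydration of a formamide: O-phosphorylation and base-induced alpha-elimination give the isocyanide. Excess Et3N at low temperature should outrun capture of the activated formyl carbon by the neighbouring sulfide, and no oxidant or metal touches sulfur or the C–Br bonds.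

Step 4
Reactants: 6 1,2,3-tribromo-5-isocyano-4-[(methylsulfanyl)methyl]benzene
Product: 9 4,5,6-tribromo-3-(methylsulfanyl)-1H-indole, via benzylic organolithium 7 (not isolated), via lithium indol-1-ide 8 (not isolated)
Conditions: LiN(iPr)2 (2 equiv), diglyme–THF, −78 °C (6 added slowly), then 0 °C; AcOH
Reagents that add atoms: none
Why: Ito–Saegusa indole synthesis, the anionic cyclisation of an ortho-alkylphenyl isocyanide. The amide base removes a benzylic proton of 6, acidified by sulfur, by the tribrominated ring and by the ortho isocyano group, to give 7. On warming, the carbanion adds to the terminal, carbene-like isocyanide carbon, which accepts the nucleophile and keeps the charge on the same atom (alpha-addition), so the pyrrole ring closes at C2–C3 in a 5-endo-dig mode that Baldwin's rules favour, giving a 2-lithio-3H-indole. A 1,3-proton shift from C3 to nitrogen, relayed by HN(iPr)2, then gives the aromatic indolide 8 irreversibly, and the acid quench gives 9. No stereocenter is formed. The step needs deprotonation at the benzylic carbon and not at the ring C–H between the isocyano group and bromine, and it needs the C–Br bonds untouched. A lithium amide does not undergo halogen–metal exchange with aryl bromides, the sulfur-bearing benzylic C–H is expected to be several pK units more acidic than the ring C–H, and inverse addition at −78 °C keeps neutral aryl bromide scarce, which is the partner needed both for bromine migration and for intermolecular addition to the isocyanide. C2 emerges as C–H at the correct oxidation level, so no redox adjustment follows.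

Step 5
Reactants: 9 4,5,6-tribromo-3-(methylsulfanyl)-1H-indole
Product: 10 2,4,5,6-tetrabromo-3-(methylsulfanyl)-1H-indole
Conditions: NBS (1.0 equiv), CH2Cl2, −78 to 0 °C, dark
Reagents that add atoms: N-bromosuccinimide, O=C1CCC(=O)N1Br
Why: Electrophilic bromination of a 3-sulfanylindole: with C3 blocked, attack at C3 (or at sulfur) is followed by 1,2-migration of bromine to C2 and loss of the C2 proton, a known course for 3-(methylsulfanyl)indoles with NBS. The benzene ring, deactivated by three bromines, and the hindered C7 should not compete at one equivalent.

## Compound list

1 | 3,4,5-tribromoaniline | Nc1cc(Br)c(Br)c(Br)c1 | starting material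
2 | dimethyl[(3,4,5-tribromophenyl)amino]sulfonium chloride | C[S+](C)Nc1cc(Br)c(Br)c(Br)c1.[Cl-] | intermediate (not isolated)
3 | S,S-dimethyl-N-(3,4,5-tribromophenyl)sulfilimine | CS(C)=Nc1cc(Br)c(Br)c(Br)c1 | intermediate (not isolated)
4 | 3,4,5-tribromo-2-[(methylsulfanyl)methyl]aniline | CSCc1c(N)cc(Br)c(Br)c1Br | intermediate
5 | N-{3,4,5-tribromo-2-[(methylsulfanyl)methyl]phenyl}formamide | CSCc1c(NC=O)cc(Br)c(Br)c1Br | intermediate
6 | 1,2,3-tribromo-5-isocyano-4-[(methylsulfanyl)methyl]benzene | CSCc1c([N+]#[C-])cc(Br)c(Br)c1Br | intermediate
7 | [(2,3,4-tribromo-6-isocyanophenyl)(methylsulfanyl)methyl]lithium (racemic, configurationally labile) | CSC([Li])c1c([N+]#[C-])cc(Br)c(Br)c1Br | intermediate (not isolated)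
8 | lithium 4,5,6-tribromo-3-(methylsulfanyl)indol-1-ide | [Li+].CSc1c[n-]c2cc(Br)c(Br)c(Br)c12 | intermediate (not isolated)
9 | 4,5,6-tribromo-3-(methylsulfanyl)-1H-indole | CSc1c[nH]c2cc(Br)c(Br)c(Br)c12 | intermediate
10 | 2,4,5,6-tetrabromo-3-(methylsulfanyl)-1H-indole | CSc1c(Br)[nH]c2cc(Br)c(Br)c(Br)c12 | target

## Step count and least certain steps

Total step count: 5. Longest linear sequence: 5 steps (1 to 10).

**Step 4 (key step).** The most likely failure is deprotonation of the ring C–H between the isocyano group and bromine, followed by bromine migration between aryl-lithium and aryl bromide species. Addition of the amide to the isocyanide carbon, or intermolecular addition of the carbanion to a second isocyanide, could also compete if ring closure of the sulfur-stabilised (less nucleophilic) carbanion is slow. The fallback avoids strong base altogether; it sets out from 1 and returns to the route at 9. Compound 1 would be subjected to the Gassman indole sequence with NCS and (methylsulfanyl)acetaldehyde dimethyl acetal, then Et3N. The same type of [2,3] shift as in step 1 should give 3,4,5-tribromo-2-[2,2-dimethoxy-1-(methylsulfanyl)ethyl]aniline F1 (racemic). Dilute HCl in ether would then close the ring at N1–C2 with loss of two molecules of methanol to give 9.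

**Step 1.** The weakly nucleophilic aniline may form the N–S bond slowly. The stabilised sulfilimine of so electron-poor an aniline may resist tautomerisation to the ylide, so that the rearrangement stalls. The shift to a carbon flanked by bromine may be hindered, or a second ortho-alkylation may follow. The fallback replaces the sigmatropic shift by a cross-coupling; it sets out from 1 and returns at 4. Iodination of 1 with N-iodosuccinimide in AcOH should give 3,4,5-tribromo-2-iodoaniline F2, since only the two equivalent ortho positions are open. A Migita–Kosugi–Stille coupling with tributyl[(methylsulfanyl)methyl]stannane (Pd(PPh3)4, toluene, 80 °C) would then give 4; it relies on oxidative addition of zerovalent palladium being faster at C–I than at C–Br.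

**Step 5.** The brominating agent may attack sulfur, leading to Pummerer-type bromination of the S-methyl group or to sulfoxide formation on work-up. Further bromination at N1 or C7, or acid-promoted loss of the sulfenyl group by traces of HBr, are also possible. The fallback replaces electrophilic attack on the π-system by deprotonation at C2; it sets out from 9 and returns at 10. Compound 9 would be protected with Boc2O and DMAP as tert-butyl 4,5,6-tribromo-3-(methylsulfanyl)-1H-indole-1-carboxylate F3. Lithiation at C2 with LiN(iPr)2 at −78 °C, directed by the carbamate, and a quench with 1,2-dibromo-1,1,2,2-tetrachloroethane would give tert-butyl 2,4,5,6-tetrabromo-3-(methylsulfanyl)-1H-indole-1-carboxylate F4. Methanolysis with K2CO3 in MeOH would remove the carbamate to give 10.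

## Further compounds

F1 | step 4 | 3,4,5-tribromo-2-[2,2-dimethoxy-1-(methylsulfanyl)ethyl]aniline (racemic) | COC(OC)C(SC)c1c(N)cc(Br)c(Br)c1Br
F2 | step 1 | 3,4,5-tribromo-2-iodoaniline | Nc1cc(Br)c(Br)c(Br)c1I
F3 | step 5 | tert-butyl 4,5,6-tribromo-3-(methylsulfanyl)-1H-indole-1-carboxylate | CSc1cn(C(=O)OC(C)(C)C)c2cc(Br)c(Br)c(Br)c12
F4 | step 5 | tert-butyl 2,4,5,6-tetrabromo-3-(methylsulfanyl)-1H-indole-1-carboxylate | CSc1c(Br)n(C(=O)OC(C)(C)C)c2cc(Br)c(Br)c(Br)c12
A1 | alternative 1 | 4,5,6-tribromo-1H-indole | Brc1cc2[nH]ccc2c(Br)c1Br
A2 | alternative 2 | 4,5,6-tribromo-3-(methylsulfanyl)-1,3-dihydro-2H-indol-2-one (racemic) | CSC1C(=O)Nc2cc(Br)c(Br)c(Br)c12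
A3 | alternative 3 | 3,4,5-tribromobenzyne (1,2,3-tribromo-4,5-didehydrobenzene) | BrC1=C(Br)C(Br)=CC#C1
A4 | alternative 3 | 4,5,6-tribromo-1-(4-methylbenzenesulfonyl)-1,2-dihydro-3H-indol-3-one | Cc1ccc(cc1)S(=O)(=O)N1CC(=O)c2c(Br)c(Br)c(Br)cc12
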